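**Retrosynthetic overview**
1. The route rests on the two ortho-hydroxyaryl ketone units of the target: the C1′ carbonyl next to the free C2′ hydroxyl on ring A (the methoxylated ring) and the C1″ carbonyl next to the free C2″ hydroxyl on ring A′.
2. After removal of two silyl groups from the ring B and B′ phenols, both C(=O)–Cα bonds are cut at once: a twofold rhodium hydroacylation of a terminal 4-silyloxyphenylacetylene by the formyl C–H bonds of a diaryl ether bis-salicylaldehyde, which also sets both E alkenes.
3. The bis-salicylaldehyde comes from 4-(3-hydroxyphenoxy)-3-methoxyphenol by twofold ortho-formylation; this bisphenol comes from SNAr of resorcinol on 4-fluoro-3-methoxybenzaldehyde, then Baeyer–Villiger/Dakin exchange of formyl for hydroxyl.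
4. The alkyne comes from 4-iodophenol by O-silylation, Sonogashira coupling with ethynyltrimethylsilane and C-desilylation.
5. No ring is formed: the four benzene rings are bought, the ether oxygen joins rings A and A′ first, and the two enone bridges to rings B and B′ are made last and together.

Key step: step 7

Remark: the ring B phenols are carried as triisopropylsilyl ethers, because a phenolic tert-butyldimethylsilyl ether would be at risk in the methanolic carbonate of step 6; the key step is otherwise unaffected by this choice.

**Step 1**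
Reactants: 1 resorcinol (4 equiv); 2 4-fluoro-3-methoxybenzaldehyde
Product: 3 4-(3-hydroxyphenoxy)-3-methoxybenzaldehyde
Conditions: K2CO3, DMSO, 100 °C, argon
Reagents that add atoms: none
Why: Nucleophilic aromatic substitution (SNAr), in which the fluoride para to the formyl group is displaced through a Meisenheimer adduct and the large excess of resorcinol monophenoxide should hold the reaction at the mono-aryl ether.

**Step 2**
Reactants: 3 4-(3-hydroxyphenoxy)-3-methoxybenzaldehyde
Product: 5 4-(3-hydroxyphenoxy)-3-methoxyphenol, via aryl formate 4 (not isolated)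
Conditions: mCPBA, CH2Cl2, 0 °C to rt; then K2CO3 (cat.), MeOH, rt
Reagents that add atoms: meta-chloroperoxybenzoic acid (mCPBA), OOC(=O)c1cccc(Cl)c1
Why: Baeyer–Villiger (Dakin-type) oxidation, in which the aryl group, made electron-rich by the para aryloxy oxygen, should migrate in the Criegee adduct in preference to hydride, and the formate is then cleaved by methanolysis.

**Step 3**
Reactants: 5 4-(3-hydroxyphenoxy)-3-methoxyphenol
Product: 7 5-(4-formyl-3-hydroxyphenoxy)-2-hydroxy-4-methoxybenzaldehyde, via bis(hydroxymethyl)bisphenol 6 (not isolated)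
Conditions: MgCl2, Et3N, (CH2O)n, THF, reflux; then aq. HCl
Reagents that add atoms: paraformaldehyde (source of formaldehyde), C=O
Why: Twofold Casnati–Skattebøl ortho-formylation, in which each magnesium phenoxide delivers formaldehyde only to an ortho carbon, the open ortho carbon para to an ether oxygen should react in both rings rather than the one flanked by two oxygens, and further formaldehyde accepts hydride from the hydroxymethyl groups of 6 (Oppenauer-type) to give the aldehydes.

**Step 4**
Reactants: 8 4-iodophenol
Product: 9 (4-iodophenoxy)tri(propan-2-yl)silane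
Conditions: TIPSCl, imidazole, DMF, rt
Reagents that add atoms: chlorotri(propan-2-yl)silane (TIPSCl), CC(C)[Si](Cl)(C(C)C)C(C)C
Why: Standard imidazole-promoted O-silylation of a phenol, with no competing functionality in the substrate.

**Step 5**
Reactants: 9 (4-iodophenoxy)tri(propan-2-yl)silane; 10 ethynyltrimethylsilane
Product: 11 trimethyl[(4-{[tri(propan-2-yl)silyl]oxy}phenyl)ethynyl]silane
Conditions: PdCl2(PPh3)2 (2 mol%), CuI (4 mol%), Et3N, THF, rt
Reagents that add atoms: none
Why: Sonogashira coupling, in which the aryl iodide adds oxidatively to zerovalent palladium, the copper acetylide transmetalates and reductive elimination forms the aryl–alkyne bond, while both silyl groups are inert.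

**Step 6**
Reactants: 11 trimethyl[(4-{[tri(propan-2-yl)silyl]oxy}phenyl)ethynyl]silane
Product: 12 (4-ethynylphenoxy)tri(propan-2-yl)silane
Conditions: K2CO3 (0.2 equiv), MeOH/THF, 0 °C to rt
Reagents that add atoms: none
Why: Methoxide-mediated protodesilylation of the alkynyl C–Si bond, which is far more labile than the hindered aryl triisopropylsilyl ether under brief exposure to catalytic carbonate.

**Step 7**
Reactants: 7 5-(4-formyl-3-hydroxyphenoxy)-2-hydroxy-4-methoxybenzaldehyde; 12 (4-ethynylphenoxy)tri(propan-2-yl)silane (3 equiv)
Product: 13 (2E)-1-[2-hydroxy-5-(3-hydroxy-4-{(2E)-3-[4-(triisopropylsilyloxy)phenyl]prop-2-enoyl}phenoxy)-4-methoxyphenyl]-3-[4-(triisopropylsilyloxy)phenyl]prop-2-en-1-one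
Conditions: [RhCl(cod)]2 (5 mol%), dppf [Fe(C5H4PPh2)2] (10 mol%), Na2CO3 (20 mol%), toluene, 90 °C, 12 added slowly
Reagents that add atoms: none
Why: Chelation-assisted intermolecular alkyne hydroacylation: carbonate turns each ortho phenol of 7 into a rhodium phenoxide, monovalent rhodium inserts into the neighbouring formyl C–H bond to give a five-membered acyl hydride chelate of trivalent rhodium that resists decarbonylation, alkyne 12 inserts syn into Rh–H, and C–C reductive elimination releases the enone. The closest known reaction is the coupling of simple salicylaldehydes with alkynes under [RhCl(cod)]2, a bisphosphine and Na2CO3 to give 2-hydroxyaryl vinyl ketones, here run twice on one substrate. No ring closes and no stereocentre forms; both C(=O)–Cα bonds are made, and the E geometry of each alkene follows from the syn delivery of acyl and hydride across the triple bond. The step needs linear rather than branched addition, which the hydrometalation should give by placing rhodium on the unsubstituted alkyne carbon, away from the aryl group and the bulky dppf sphere; slow addition of excess 12 should limit alkyne oligomerisation, and catalytic weak base in toluene should keep the 2-hydroxychalcone units from closing to flavanones. The two salicylaldehyde units are insulated from each other by the ether oxygen, so the second addition should proceed like the first.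

**Step 8**
Reactants: 13 bis(triisopropylsilyl) ether of the target
Product: 14 (2E)-1-[2-hydroxy-5-(3-hydroxy-4-{(2E)-3-(4-hydroxyphenyl)prop-2-enoyl}phenoxy)-4-methoxyphenyl]-3-(4-hydroxyphenyl)prop-2-en-1-one (the target bichalcone)
Conditions: Bu4NF, AcOH, THF, 0 °C
Reagents that add atoms: none
Why: Fluoride-induced cleavage of the two aryl Si–O bonds (desilylation), with acetic acid buffering the phenoxides so that the 2-hydroxychalcone units should neither undergo oxa-Michael closure nor lose their E geometry.

**Compound list**
1 | resorcinol (benzene-1,3-diol) | Oc1cccc(O)c1 | starting material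
2 | 4-fluoro-3-methoxybenzaldehyde | COc1cc(C=O)ccc1F | starting material
3 | 4-(3-hydroxyphenoxy)-3-methoxybenzaldehyde | COc1cc(C=O)ccc1Oc1cccc(O)c1 | intermediate
4 | 4-(3-hydroxyphenoxy)-3-methoxyphenyl formate (not isolated) | COc1cc(OC=O)ccc1Oc1cccc(O)c1 | intermediate
5 | 4-(3-hydroxyphenoxy)-3-methoxyphenol | COc1cc(O)ccc1Oc1cccc(O)c1 | intermediate
6 | 2-(hydroxymethyl)-4-[3-hydroxy-4-(hydroxymethyl)phenoxy]-5-methoxyphenol (not isolated) | COc1cc(O)c(CO)cc1Oc1ccc(CO)c(O)c1 | intermediate
7 | 5-(4-formyl-3-hydroxyphenoxy)-2-hydroxy-4-methoxybenzaldehyde | COc1cc(O)c(C=O)cc1Oc1ccc(C=O)c(O)c1 | intermediate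
8 | 4-iodophenol | Oc1ccc(I)cc1 | starting material
9 | (4-iodophenoxy)tri(propan-2-yl)silane | CC(C)[Si](Oc1ccc(I)cc1)(C(C)C)C(C)C | intermediate
10 | ethynyltrimethylsilane | C#C[Si](C)(C)C | starting material
11 | trimethyl[(4-{[tri(propan-2-yl)silyl]oxy}phenyl)ethynyl]silane | CC(C)[Si](Oc1ccc(C#C[Si](C)(C)C)cc1)(C(C)C)C(C)C | intermediate
12 | (4-ethynylphenoxy)tri(propan-2-yl)silane | C#Cc1ccc(O[Si](C(C)C)(C(C)C)C(C)C)cc1 | intermediate
13 | (2E)-1-[2-hydroxy-5-(3-hydroxy-4-{(2E)-3-[4-(triisopropylsilyloxy)phenyl]prop-2-enoyl}phenoxy)-4-methoxyphenyl]-3-[4-(triisopropylsilyloxy)phenyl]prop-2-en-1-one | COc1cc(O)c(C(=O)/C=C/c2ccc(O[Si](C(C)C)(C(C)C)C(C)C)cc2)cc1Oc1ccc(C(=O)/C=C/c2ccc(O[Si](C(C)C)(C(C)C)C(C)C)cc2)c(O)c1 | intermediate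
14 | (2E)-1-[2-hydroxy-5-(3-hydroxy-4-{(2E)-3-(4-hydroxyphenyl)prop-2-enoyl}phenoxy)-4-methoxyphenyl]-3-(4-hydroxyphenyl)prop-2-en-1-one | COc1cc(O)c(C(=O)/C=C/c2ccc(O)cc2)cc1Oc1ccc(C(=O)/C=C/c2ccc(O)cc2)c(O)c1 | target

**Step count**
Total steps: 8. Longest linear sequence: 5 steps (steps 1, 2, 3, 7, 8; the alkyne branch, steps 4, 5, 6, 7, 8, is equally long).

**Steps most likely to fail**

Step 7. The hydrometalation may place rhodium on the aryl-bearing alkyne carbon and give branched enone. The alkyne may also be consumed by rhodium-mediated oligomerisation, the reaction may stop after one hydroacylation, or the product may close to a flavanone. The fallback sets out from 5 and returns at 14. Twofold ortho-acetylation of 5 (AcOH, BF3·OEt2, 90 °C, Friedel–Crafts/Fries type, directed ortho to each hydroxyl and para to an ether oxygen) would give the diketone 1-[5-(4-acetyl-3-hydroxyphenoxy)-2-hydroxy-4-methoxyphenyl]ethan-1-one F1. Twofold Claisen–Schmidt condensation of F1 with commercial 4-(methoxymethoxy)benzaldehyde (KOH, EtOH, rt) would give the bis(methoxymethyl) ether of the target F2 with both alkenes E. Aqueous HCl in THF at 50 °C would then remove both acetal groups and give 14.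

Step 3. One ring may remain unformylated, formaldehyde may bridge the electron-rich rings through methylene groups, or some attack may occur at the ortho carbon between the two oxygens of ring A′. The fallback sets out from 5 and returns at 7. Heating 5 with phenylboronic acid, paraformaldehyde and catalytic propanoic acid in toluene with removal of water confines each phenol to a single templated ortho-hydroxymethylation and would give 7-methoxy-2-phenyl-6-[(2-phenyl-4H-1,3,2-benzodioxaborin-7-yl)oxy]-4H-1,3,2-benzodioxaborin F3. Transesterification of F3 with propane-1,3-diol would release 6, isolated here, and MnO2 in CH2Cl2 would oxidise its two benzylic alcohols to give 7.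

Step 1. The remaining phenol of 3 may be arylated a second time, or substitution may be slow because the ortho methoxy group donates into the carbon bearing fluorine. The fallback sets out from 2 and returns at 5. SNAr of 2 with commercial 3-(benzyloxy)phenol (K2CO3, DMSO, 110 °C), which has a single free phenol, would give 4-[3-(benzyloxy)phenoxy]-3-methoxybenzaldehyde F4. Oxidation with mCPBA would pass through 4-[3-(benzyloxy)phenoxy]-3-methoxyphenyl formate F5 (not isolated), and methanolysis would give 4-[3-(benzyloxy)phenoxy]-3-methoxyphenol F6. Hydrogenolysis of F6 (H2, Pd on carbon, EtOAc) would give 5.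

**Further compounds**
F1 | step 7 | 1-[5-(4-acetyl-3-hydroxyphenoxy)-2-hydroxy-4-methoxyphenyl]ethan-1-one | COc1cc(O)c(C(C)=O)cc1Oc1ccc(C(C)=O)c(O)c1
F2 | step 7 | (2E)-1-[2-hydroxy-5-(3-hydroxy-4-{(2E)-3-[4-(methoxymethoxy)phenyl]prop-2-enoyl}phenoxy)-4-methoxyphenyl]-3-[4-(methoxymethoxy)phenyl]prop-2-en-1-one | COc1cc(O)c(C(=O)/C=C/c2ccc(OCOC)cc2)cc1Oc1ccc(C(=O)/C=C/c2ccc(OCOC)cc2)c(O)c1
F3 | step 3 | 7-methoxy-2-phenyl-6-[(2-phenyl-4H-1,3,2-benzodioxaborin-7-yl)oxy]-4H-1,3,2-benzodioxaborin | COc1cc2OB(c3ccccc3)OCc2cc1Oc1ccc2COB(c3ccccc3)Oc2c1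
F4 | step 1 | 4-[3-(benzyloxy)phenoxy]-3-methoxybenzaldehyde | COc1cc(C=O)ccc1Oc1cccc(OCc2ccccc2)c1
F5 | step 1 | 4-[3-(benzyloxy)phenoxy]-3-methoxyphenyl formate | COc1cc(OC=O)ccc1Oc1cccc(OCc2ccccc2)c1
F6 | step 1 | 4-[3-(benzyloxy)phenoxy]-3-methoxyphenol | COc1cc(O)ccc1Oc1cccc(OCc2ccccc2)c1
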